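**Plan** (numbering: ring CH = C14, then C1, C2=C3(Me), C4, C5, C6=C7(Me), C8, C9, C10=C11(Me), C12, C13 around the ring; carbinol carbon = C15)
- Cuts: the 14-membered ring is opened at C8–C9 (last C–C bond; helpers are PhSO2 on C9 and an O-carbonate on C6), then the chain is cut at C1–C2 (Negishi), C11–C12 (B-alkyl Suzuki) and C13–C14 (epoxide opening), back to (2E,6E)-farnesol, which supplies C1, C14, C15 and the whole side chain.
- Forward: farnesol → epoxy alcohol → 2-vinyl-1,3-diol → arm A (C13 to C9, allylic sulfone) → arm B (C1 to C8, isopropenyl carbinol) → carbonate → closure of the 14-membered ring at C8–C9 → reductive loss of the sulfone.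
- Enabling feature: C8–C9 is the central σ-bond of the ring 1,5-diene C6=C7–C8–C9–C10=C11. C9 is allylic to C10=C11, so a sulfone there gives a soft carbanion and is later excised through that allyl system. C8 is the free end of the allyl unit C6–C7(Me)–C8, so one π-allyl palladium event from a C6 carbonate closes the ring and creates the C6=C7 olefin.
- Stereochemistry: C15 from Sharpless epoxidation of farnesol, C14 by SN2 inversion in the cuprate opening; C2=C3 from carboalumination, C10=C11 from hydrozirconation, C6=C7 from the syn π-allyl complex, side-chain olefin from farnesol.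

Key step: step 15

Remark: the C6 carbinol centre of arm B is carried as a racemate (C6 epimer mixtures after the fragment union); this is harmless because C6 becomes sp2 in the ring closure.

**Step 1**
Reactants: 1 but-2-yn-1-ol
Product: 3 (E)-3-iodobut-2-en-1-ol, via alkenylzirconocene 2 (not isolated)
Conditions: Cp2Zr(H)Cl (2.2 equiv), THF, rt then 40 °C; I2, −78 to 0 °C
Reagents that add atoms: iodine, I-I
Why: Hydrozirconation–iodination: the first equivalent of Cp2Zr(H)Cl converts the hydroxyl into its zirconium alkoxide, syn addition of Zr–H to the alkyne equilibrates under the excess hydride to the less hindered C3-zirconium isomer, and iodinolysis with retention should give the E vinyl iodide.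

**Step 2**
Reactants: 3 (E)-3-iodobut-2-en-1-ol
Product: 5 [(2E)-3-iodobut-2-en-1-yl]sulfonylbenzene, via allylic bromide 4 (not isolated)
Conditions: PBr3 (0.4 equiv), Et2O, 0 °C; then PhSO2Na, DMF, rt
Reagents that add atoms: sodium benzenesulfinate, [Na+].[O-]S(=O)c1ccccc1
Why: Bromination of the primary allylic alcohol and SN2 S-alkylation of the sulfinate should give the allylic sulfone without touching the vinyl iodide or the olefin geometry.

**Step 3**
Reactants: 6 pent-4-yn-1-ol
Product: 8 (4E)-5-iodo-4-methylpent-4-en-1-ol, via alkenylalane 7 (not isolated)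
Conditions: AlMe3 (3 equiv), Cp2ZrCl2 (0.25 equiv), CH2Cl2, 0 °C to rt; I2, THF, −30 to 0 °C
Reagents that add atoms: trimethylaluminium, C[Al](C)C; iodine, I-I
Why: Zirconium-catalysed carboalumination (Negishi carboalumination) adds methyl and aluminium syn across the terminal alkyne with methyl on the internal carbon, and iodinolysis with retention should give the E trisubstituted vinyl iodide that later becomes C2=C3.

**Step 4**
Reactants: 8 (4E)-5-iodo-4-methylpent-4-en-1-ol
Product: 9 (4E)-5-iodo-4-methylpent-4-enal
Conditions: Dess–Martin periodinane, CH2Cl2, 0 °C to rt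
Reagents that add atoms: none
Why: Dess–Martin oxidation of the primary alcohol stops at the aldehyde and leaves the vinyl iodide untouched.

**Step 5**
Reactants: 9 (4E)-5-iodo-4-methylpent-4-enal
Product: 10 (6E)-7-iodo-2,6-dimethylhepta-1,6-dien-3-ol (racemic)
Conditions: isopropenylmagnesium bromide, THF, −78 °C
Reagents that add atoms: isopropenylmagnesium bromide, CC(=C)[Mg]Br
Why: Grignard 1,2-addition to the aldehyde is faster than iodine–magnesium exchange at low temperature; the carbinol centre (the later C6) is made racemic on purpose because it becomes sp2 in step 15.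

**Step 6**
Reactants: 10 (6E)-7-iodo-2,6-dimethylhepta-1,6-dien-3-ol
Product: 11 triethyl{[(6E)-7-iodo-2,6-dimethylhepta-1,6-dien-3-yl]oxy}silane
Conditions: Et3SiCl, imidazole, CH2Cl2, 0 °C to rt
Reagents that add atoms: chlorotriethylsilane, CC[Si](CC)(CC)Cl
Why: Standard silylation masks the secondary allylic hydroxyl for the organozinc coupling as an ether that zerovalent palladium does not ionise and that falls together with the second silyl group in step 13.

**Step 7**
Reactants: 12 (2E,6E)-farnesol
Product: 13 (2S,3S)-2,3-epoxyfarnesol
Conditions: Ti(OiPr)4 (5 mol %), L-(+)-diethyl tartrate (6 mol %), t-BuOOH, 4 Å molecular sieves, CH2Cl2, −20 °C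
Reagents that add atoms: tert-butyl hydroperoxide, CC(C)(C)OO
Why: Sharpless asymmetric epoxidation: the titanium tartrate complex epoxidises only the allylic 2,3-olefin and L-(+)-tartrate delivers oxygen to the face that gives the (2S,3S)-epoxide, which fixes the later C15 and, for now, C14.

**Step 8**
Reactants: 13 (2S,3S)-2,3-epoxyfarnesol
Product: 14 (2R,3S,6E)-2-ethenyl-3,7,11-trimethyldodeca-6,10-diene-1,3-diol
Conditions: vinylmagnesium bromide (4 equiv), CuI (20 mol %), THF/Et2O, −30 to 0 °C
Reagents that add atoms: vinylmagnesium bromide, C=C[Mg]Br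
Why: Copper-catalysed Grignard opening of the 2,3-epoxy alcohol: the vinylcopper species attacks C2, the only epoxide carbon open to SN2 because C3 is fully substituted, with inversion, so that the later C14 is set from the epoxide while C15 keeps its oxygen and configuration.

**Step 9**
Reactants: 14 (2R,3S,6E)-2-ethenyl-3,7,11-trimethyldodeca-6,10-diene-1,3-diol; 5 [(2E)-3-iodobut-2-en-1-yl]sulfonylbenzene
Product: 16 (2R,3S,6E)-2-[(3E)-3-methyl-5-(phenylsulfonyl)pent-3-en-1-yl]-3,7,11-trimethyldodeca-6,10-diene-1,3-diol, via B-alkyl-9-BBN borane 15 (not isolated)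
Conditions: 9-BBN (2.2 equiv), THF, 0 °C to rt; then 5, PdCl2(dppf) (5 mol %), aq K3PO4, DMF, rt
Reagents that add atoms: none
Why: 9-BBN hydroborates only the monosubstituted vinyl group (boron on the terminal carbon C12; one equivalent is consumed by the primary hydroxyl as a borinate that hydrolyses on work-up), and the B-alkyl Suzuki–Miyaura coupling proceeds with retention at the vinyl iodide, giving the E C10=C11 olefin.

**Step 10**
Reactants: 16 sulfone diol
Product: 17 primary iodide (CH2OH at C1 of 16 converted into CH2I)
Conditions: I2, PPh3, imidazole, CH2Cl2, 0 °C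
Reagents that add atoms: iodine, I-I
Why: Appel-type iodination converts only the primary hydroxyl because the tertiary hydroxyl is too hindered to be displaced through its alkoxyphosphonium salt.

**Step 11**
Reactants: 17 primary iodide
Product: 18 tertiary triethylsilyl ether of 17
Conditions: Et3SiOTf, 2,6-lutidine, CH2Cl2, −78 to 0 °C
Reagents that add atoms: triethylsilyl trifluoromethanesulfonate, CC[Si](CC)(CC)OS(=O)(=O)C(F)(F)F
Why: The silyl triflate silylates the hindered tertiary alcohol and so removes the only O–H proton before the organozinc reagent is made.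

**Step 12**
Reactants: 18 silylated iodide; 11 triethyl{[(6E)-7-iodo-2,6-dimethylhepta-1,6-dien-3-yl]oxy}silane
Product: 20 bis(triethylsilyl) seco compound (C1–C2 bond formed; C6 epimers), via alkylzinc iodide 19 (not isolated)
Conditions: Zn dust (activated), LiCl, THF, 40 °C; then 11, PdCl2(dppf) (5 mol %), THF/NMP, rt to 40 °C
Reagents that add atoms: none
Why: Negishi coupling: zinc inserts into the primary C–I bond to give an alkylzinc iodide that tolerates the sulfone and the silyl ethers, and the palladium-catalysed sp3–sp2 coupling with the vinyl iodide proceeds with retention, giving the E C2=C3 olefin.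

**Step 13**
Reactants: 20 bis(triethylsilyl) seco compound
Product: 21 seco diol (C6-OH and C15-OH free; C6 epimers)
Conditions: HF·pyridine, pyridine, THF, 0 °C to rt
Reagents that add atoms: none
Why: Buffered fluoride cleaves both triethylsilyl ethers without base that could isomerise the allylic sulfone and without acid strong enough to ionise the allylic carbinol.

**Step 14**
Reactants: 21 seco diol
Product: 22 C6 tert-butyl carbonate of 21 (C6 epimers)
Conditions: Boc2O, DMAP (20 mol %), CH2Cl2, 0 °C to rt
Reagents that add atoms: di-tert-butyl dicarbonate, CC(C)(C)OC(=O)OC(=O)OC(C)(C)C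
Why: DMAP-catalysed acylation carbonates the secondary allylic hydroxyl selectively because the tertiary hydroxyl is too hindered and the sulfone is not deprotonated under these neutral conditions.

**Step 15**
Reactants: 22 C6 tert-butyl carbonate
Product: 23 C9-phenylsulfonyl colleterpenol (14-membered ring; both epimers at C9)
Conditions: Pd(PPh3)4 (10 mol %), dppe (10 mol %), THF, 40 °C, 22 added by syringe pump over 12 h (final 2 mM)
Reagents that add atoms: none
Why: Zerovalent palladium ionises the allylic tert-butyl carbonate with inversion to the C6–C7–C8 π-allyl palladium cation, CO2 and tert-butoxide; the tert-butoxide deprotonates the allylic sulfone at C9 and the soft α-sulfonyl carbanion attacks the CH2 terminus C8 on the face away from palladium, forming C8–C9. The closest known reaction type is the Tsuji–Trost allylic alkylation under neutral allylic carbonate conditions, as used for macrocyclisation with sulfone-stabilised carbanions. The 14-membered carbocycle closes in the endo mode with respect to the allyl unit (attack at the distal terminus C8), the competing exo closure at C6 to a 12-membered ring being disfavoured because C6 is secondary and flanked by the C7 methyl. No stereocentre of the target is made: the racemic C6 centre becomes sp2, the new C9 centre is uncontrolled and is removed in step 16, and C14 and C15 are remote and not touched. The E geometry of the new C6=C7 olefin should come from attack on the more stable syn π-allyl isomer (C5 syn), which can equilibrate by η3–η1–η3 isomerisation because ring closure at high dilution is slow. α-Attack of the sulfonyl allyl anion is secured by the fully substituted γ-carbon C11, ionisation of the carbonate in preference to the allylic sulfone by the mild temperature, and ring closure in preference to oligomerisation by slow addition and by the fact that base is released only as each π-allyl cation is formed, so that no stock of carbanion builds up.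

**Step 16**
Reactants: 23 C9-phenylsulfonyl colleterpenol
Product: 24 colleterpenol
Conditions: PdCl2(dppp) (10 mol %), LiBHEt3 (4 equiv), THF, 0 °C to rt
Reagents that add atoms: none
Why: Palladium-catalysed hydride reduction of the allylic sulfone: ionisation gives the C9–C10–C11 π-allyl complex, hydride is delivered to the less substituted terminus C9, and the E C10=C11 olefin should be kept because syn/anti exchange at the fully substituted C11 terminus is slow; the free tertiary hydroxyl only consumes one equivalent of hydride.

**Compound list**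
1 | but-2-yn-1-ol | CC#CCO | starting material
2 | alkenylzirconocene chloride from 1 (Zr on C3, trans to CH2O; hydroxyl as zirconocene alkoxide) | C/C(=C\CO[Zr](Cl)(C1C=CC=C1)C1C=CC=C1)[Zr](Cl)(C1C=CC=C1)C1C=CC=C1 | intermediate
3 | (E)-3-iodobut-2-en-1-ol | C/C(I)=C\CO | intermediate
4 | (E)-1-bromo-3-iodobut-2-ene | C/C(I)=C\CBr | intermediate
5 | [(2E)-3-iodobut-2-en-1-yl]sulfonylbenzene (arm A fragment) | C/C(I)=C\CS(=O)(=O)c1ccccc1 | intermediate
6 | pent-4-yn-1-ol | C#CCCCO | starting material
7 | (E)-alkenyldimethylalane from 6 (Al cis to the new methyl; hydroxyl as O-AlMe2) | C[Al](C)/C=C(\C)CCCO[Al](C)C | intermediate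
8 | (4E)-5-iodo-4-methylpent-4-en-1-ol | I/C=C(\C)CCCO | intermediate
9 | (4E)-5-iodo-4-methylpent-4-enal | I/C=C(\C)CCC=O | intermediate
10 | (6E)-7-iodo-2,6-dimethylhepta-1,6-dien-3-ol (racemic) | I/C=C(\C)CCC(O)C(C)=C | intermediate
11 | triethyl{[(6E)-7-iodo-2,6-dimethylhepta-1,6-dien-3-yl]oxy}silane (racemic; arm B fragment) | I/C=C(\C)CCC(O[Si](CC)(CC)CC)C(C)=C | intermediate
12 | (2E,6E)-farnesol | CC(C)=CCC/C(C)=C/CC/C(C)=C/CO | starting material
13 | (2S,3S)-2,3-epoxyfarnesol | CC(C)=CCC/C(C)=C/CC[C@]1(C)O[C@H]1CO | intermediate
14 | (2R,3S,6E)-2-ethenyl-3,7,11-trimethyldodeca-6,10-diene-1,3-diol | CC(C)=CCC/C(C)=C/CC[C@](C)(O)[C@H](C=C)CO | intermediate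
15 | B-alkyl-9-BBN borane of 14 (boron on C12; primary hydroxyl as 9-BBN borinate) | CC(C)=CCC/C(C)=C/CC[C@](C)(O)[C@H](CCB1C2CCCC1CCC2)COB1C2CCCC1CCC2 | intermediate
16 | (2R,3S,6E)-2-[(3E)-3-methyl-5-(phenylsulfonyl)pent-3-en-1-yl]-3,7,11-trimethyldodeca-6,10-diene-1,3-diol | CC(C)=CCC/C(C)=C/CC[C@](C)(O)[C@H](CC/C(C)=C/CS(=O)(=O)c1ccccc1)CO | intermediate
17 | primary iodide from 16 (C1 CH2I; C14 and C15 as in 16) | CC(C)=CCC/C(C)=C/CC[C@](C)(O)[C@H](CC/C(C)=C/CS(=O)(=O)c1ccccc1)CI | intermediate
18 | tertiary (C15) triethylsilyl ether of 17 | CC(C)=CCC/C(C)=C/CC[C@](C)(O[Si](CC)(CC)CC)[C@H](CC/C(C)=C/CS(=O)(=O)c1ccccc1)CI | intermediate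
19 | alkylzinc iodide of 18 (C1–ZnI) | CC(C)=CCC/C(C)=C/CC[C@](C)(O[Si](CC)(CC)CC)[C@H](CC/C(C)=C/CS(=O)(=O)c1ccccc1)C[Zn]I | intermediate
20 | bis(triethylsilyl) seco compound: C9 sulfone, (2E) and (10E) olefins, C6 silyloxy with isopropenyl, C15 silyloxy (C6 epimers) | CC(C)=CCC/C(C)=C/CC[C@](C)(O[Si](CC)(CC)CC)[C@H](CC/C(C)=C/CS(=O)(=O)c1ccccc1)C/C=C(\C)CCC(O[Si](CC)(CC)CC)C(C)=C | intermediate
21 | seco diol: 20 without both silyl groups (C6 epimers) | CC(C)=CCC/C(C)=C/CC[C@](C)(O)[C@H](CC/C(C)=C/CS(=O)(=O)c1ccccc1)C/C=C(\C)CCC(O)C(C)=C | intermediate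
22 | C6 tert-butyl carbonate of 21 (C6 epimers) | CC(C)=CCC/C(C)=C/CC[C@](C)(O)[C@H](CC/C(C)=C/CS(=O)(=O)c1ccccc1)C/C=C(\C)CCC(OC(=O)OC(C)(C)C)C(C)=C | intermediate
23 | C9-phenylsulfonyl colleterpenol: (2S,5E)-6,10-dimethyl-2-[(1R,3E,7E,11E)-4,8,12-trimethyl-10-(phenylsulfonyl)cyclotetradeca-3,7,11-trien-1-yl]undeca-5,9-dien-2-ol (both epimers at the sulfone carbon) | CC(C)=CCC/C(C)=C/CC[C@](C)(O)[C@H]1C/C=C(\C)CC/C=C(\C)CC(S(=O)(=O)c2ccccc2)/C=C(\C)CC1 | intermediate
24 | colleterpenol: (2S,5E)-6,10-dimethyl-2-[(1R,3E,7E,11E)-4,8,12-trimethylcyclotetradeca-3,7,11-trien-1-yl]undeca-5,9-dien-2-ol | CC(C)=CCC/C(C)=C/CC[C@](C)(O)[C@H]1C/C=C(\C)CC/C=C(\C)CC/C=C(\C)CC1 | target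

**Count and risks**
Total step count: 16. Longest linear sequence: 10 steps (12 to 24, steps 7 to 16; the line from 1 through steps 1, 2 and 9 to 16 is equally long).

Steps most likely to fail:

Step 15. What may go wrong: incomplete syn/anti equilibration of the π-allyl intermediate and hence erosion of the E geometry at C6=C7, β-hydride elimination to a 1,3-diene, attack at the internal allyl terminus, or intermolecular alkylation to oligomers. The fallback fixes the geometry before the ring is closed and closes the ring without a catalyst. It sets out from 21: a 1,3-transposition of the secondary allylic alcohol catalysed by Ph3SiOReO3 (Et2O, 0 °C) should give the primary (E)-allylic alcohol F1, which can be freed from any Z isomer at the acyclic stage. Appel bromination (CBr4, PPh3, CH2Cl2, −20 °C) should then give the allylic bromide F2, and intramolecular SN2 alkylation of its sulfonyl carbanion (LiHMDS, 1.1 equiv, THF, −78 to 0 °C, 1 mM) comes back to the route at 23.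

Step 8. What may go wrong: Payne rearrangement of the epoxy alkoxide followed by attack at C1, or halohydrin formation by the magnesium halide, both lowering the regioselectivity of the opening. The fallback sets out from 13: oxidation (TEMPO, PhI(OAc)2, MeCN/H2O) should give the glycidic acid F3, in which no Payne shift is possible and the carboxylate activates C2. Opening with lithium divinylcuprate (THF, −20 °C), which attacks 2,3-epoxy acids at C2 with inversion, should give the 2-vinyl-3-hydroxy acid F4, and reduction with LiAlH4 (THF, 0 °C to rt) comes back to the route at 14.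

Step 12. What may go wrong: sluggish zinc insertion at the β-branched iodide, or protonation of the alkylzinc species before transmetalation. The fallback reverses the polarity of the coupling. It sets out from 11: iodine–lithium exchange (t-BuLi, Et2O, −78 °C) should give the alkenyllithium F5, and transmetalation with ZnCl2 the alkenylzinc chloride F6. This is coupled with the unactivated primary iodide 18 (Pd2(dba)3, tricyclopentylphosphine, N-methylimidazole, THF/NMP, 60 to 80 °C; Negishi coupling of an alkyl electrophile) and comes back to the route at 20.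

**Further compounds**
F1 | step 15 | primary (2E,6E)-allylic alcohol isomer of 21 (C8-OH, C6=C7 in place) | CC(C)=CCC/C(C)=C/CC[C@](C)(O)[C@H](CC/C(C)=C/CS(=O)(=O)c1ccccc1)C/C=C(\C)CC/C=C(\C)CO
F2 | step 15 | C8 allylic bromide of F1 | CC(C)=CCC/C(C)=C/CC[C@](C)(O)[C@H](CC/C(C)=C/CS(=O)(=O)c1ccccc1)C/C=C(\C)CC/C=C(\C)CBr
F3 | step 8 | (2R,3S)-3-[(3E)-4,8-dimethylnona-3,7-dien-1-yl]-3-methyloxirane-2-carboxylic acid | CC(C)=CCC/C(C)=C/CC[C@]1(C)O[C@H]1C(O)=O
F4 | step 8 | (2S,3S,6E)-2-ethenyl-3-hydroxy-3,7,11-trimethyldodeca-6,10-dienoic acid | CC(C)=CCC/C(C)=C/CC[C@](C)(O)[C@H](C=C)C(O)=O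
F5 | step 12 | alkenyllithium from 11 (Li in place of I) | [Li]/C=C(\C)CCC(O[Si](CC)(CC)CC)C(C)=C
F6 | step 12 | alkenylzinc chloride from 11 (ZnCl in place of I) | Cl[Zn]/C=C(\C)CCC(O[Si](CC)(CC)CC)C(C)=C
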